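**Plan**
- Retrosynthesis cuts, in order: the C5–OOH bond (singlet-oxygen ene reaction of a C4=C5 alkene), the C3 ester bond, C11–C12 (carbonylation of an acetyl group), then C5–C10 and C3–C4 of the decalin.
- Feature used: ring A (C1–C5, C10) shares only C5–C10 with ring B (C5–C10). The two cuts therefore open both rings into one chain: an (E)-enal C15–C4=C5 joined through C6–C9 to a diene C10=C1–C2=C3 that carries C14, with C7 as the only stereocentre.
- The chain is cut further at C4=C5 (Wittig), C2=C3 (methylenation) and C10=C1 (Horner–Wadsworth–Emmons), and traced to (R)-carvone opened between its carbonyl carbon and its methyl-bearing carbon.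
- Forward: carvone is opened to a keto ester (steps 1–4); the diene and then the enal are built (steps 5–9); rings A and B form together (step 10); ring A is adjusted to the 3β-hydroxy-4-ene (steps 11–15); acrylate and angelate are installed (steps 16–21); the hydroperoxide comes last (step 22).
- Stereochemistry: C7 from carvone; C10 from the cycloaddition (equatorial C7 substituent in the tether chair, reinforced by the catalyst); C3 from axial hydride delivery to the enone; C5 from attack of singlet oxygen anti to the C10 methyl.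

Key step: step 10

Remark: bicyclic compounds are named on the eudesmane skeleton (C14 on C10, C15 on C4, C11–C13 on C7; "13-nor" means C7 carries only C11–C12); α/β refer to the usual drawing with the C10 methyl β.
Remark: C2 of 5 and 6 forms as both epimers and C4 of 16–19 may epimerise; neither matters, because C2 becomes a ketone carbon in step 4 and C4 becomes trigonal in step 13.

Step 1
Reactants: 1 (R)-carvone
Product: 3 (5R)-5-acetyl-2-methylcyclohex-2-en-1-one, via ozonide 2 (not isolated)
Conditions: O3, CH2Cl2, −78 °C, to the end point of a Sudan red indicator; then Me2S, −78 °C → rt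
Reagents that add atoms: ozone, O=[O+][O-]
Why: Ozonolysis with reductive work-up: the electron-rich 1,1-disubstituted side-chain alkene reacts far faster than the conjugated ring alkene, so titrated ozone should cleave only the isopropenyl group and leave the stereocentre (later C7) untouched.

Step 2
Reactants: 3 (5R)-5-acetyl-2-methylcyclohex-2-en-1-one
Product: 4 (5R)-2-methyl-5-(2-methyl-1,3-dioxolan-2-yl)cyclohex-2-en-1-one
Conditions: 1,2-bis(trimethylsilyloxy)ethane, TMSOTf (2 mol%), CH2Cl2, −78 → −20 °C; pyridine quench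
Reagents that add atoms: 1,2-bis(trimethylsilyloxy)ethane, C[Si](C)(C)OCCO[Si](C)(C)C
Why: Silyl-triflate-catalysed ketalisation (Noyori conditions) is selective for the saturated ketone over the enone and proceeds without enolisation, so the centre α to the acetyl group should not epimerise.

Step 3
Reactants: 4 (5R)-2-methyl-5-(2-methyl-1,3-dioxolan-2-yl)cyclohex-2-en-1-one
Product: 6 (5R)-2-hydroxy-2-methyl-5-(2-methyl-1,3-dioxolan-2-yl)cyclohexan-1-one (C2 epimers), via hydroperoxide 5 (not isolated)
Conditions: Mn(dpm)3 (dpm = 2,2,6,6-tetramethylheptane-3,5-dionate, 3 mol%), PhSiH3, O2 (1 atm), i-PrOH, 0 °C → rt; then P(OEt)3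
Reagents that add atoms: dioxygen, O=O
Why: Manganese-hydride conjugate reduction of the enone with capture of the α-keto radical by O2 (Mukaiyama-type reductive α-hydroxylation of enones) places oxygen regiospecifically on the methyl-bearing carbon; the new centre is lost in step 4.

Step 4
Reactants: 6 (5R)-2-hydroxy-2-methyl-5-(2-methyl-1,3-dioxolan-2-yl)cyclohexan-1-one
Product: 7 methyl (3R)-3-(2-methyl-1,3-dioxolan-2-yl)-6-oxoheptanoate
Conditions: Pb(OAc)4, pyridine, MeOH/benzene 1:1, 0 °C
Reagents that add atoms: methanol, CO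
Why: Lead tetraacetate cleavage of an α-ketol through its methanol hemiketal (glycol-type C–C cleavage) opens the ring between the carbonyl and carbinol carbons, giving a methyl ester (future C5) and a methyl ketone (future C10/C14) that are already differentiated.

Step 5
Reactants: 7 methyl (3R)-3-(2-methyl-1,3-dioxolan-2-yl)-6-oxoheptanoate; 8 triethyl phosphonoacetate
Product: 9 1-ethyl 8-methyl (2E,6R)-3-methyl-6-(2-methyl-1,3-dioxolan-2-yl)oct-2-enedioate
Conditions: NaH, THF, 0 → 50 °C; (Z)-isomer removed by chromatography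
Reagents that add atoms: triethyl phosphonoacetate (8), CCOC(=O)CP(=O)(OCC)OCC
Why: Horner–Wadsworth–Emmons olefination of the methyl ketone proceeds through the less crowded oxaphosphetane and places the ester trans to the longer chain (E); the saturated ester and the ketal are inert to the weakly basic stabilised anion.

Step 6
Reactants: 9 1-ethyl 8-methyl (2E,6R)-3-methyl-6-(2-methyl-1,3-dioxolan-2-yl)oct-2-enedioate
Product: 10 (2E,6R)-3-methyl-6-(2-methyl-1,3-dioxolan-2-yl)oct-2-ene-1,8-diol
Conditions: DIBAL-H (i-Bu2AlH, 5 equiv), CH2Cl2, −78 → 0 °C; Rochelle salt work-up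
Reagents that add atoms: none
Why: Aluminium hydride reduction of both esters gives the (E)-allylic alcohol by 1,2-reduction of the enoate and the primary alcohol from the saturated ester in one operation, the ketal being stable at or below 0 °C.

Step 7
Reactants: 10 (2E,6R)-3-methyl-6-(2-methyl-1,3-dioxolan-2-yl)oct-2-ene-1,8-diol
Product: 11 (2E,6R)-8-hydroxy-3-methyl-6-(2-methyl-1,3-dioxolan-2-yl)oct-2-enal
Conditions: activated MnO2 (excess), CH2Cl2, rt
Reagents that add atoms: none
Why: Chemoselective allylic oxidation with MnO2 converts only the allylic alcohol into the enal and leaves the saturated primary alcohol; the (E) geometry is retained.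

Step 8
Reactants: 11 (2E,6R)-8-hydroxy-3-methyl-6-(2-methyl-1,3-dioxolan-2-yl)oct-2-enal
Product: 12 (3R,6E)-6-methyl-3-(2-methyl-1,3-dioxolan-2-yl)nona-6,8-dien-1-ol
Conditions: Ph3PCH3Br, n-BuLi (2.5 equiv of ylide), THF, −78 → 0 °C
Reagents that add atoms: methyltriphenylphosphonium bromide, C[P+](c1ccccc1)(c1ccccc1)c1ccccc1.[Br-]
Why: Wittig methylenation adds the non-stabilised ylide 1,2 to the enal and extends it to the 1,3-diene without touching the trisubstituted (E) double bond; the free hydroxyl only consumes one extra equivalent of ylide.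

Step 9
Reactants: 12 (3R,6E)-6-methyl-3-(2-methyl-1,3-dioxolan-2-yl)nona-6,8-dien-1-ol; 13 (triphenylphosphoranylidene)acetaldehyde
Product: 15 (2E,5R,8E)-8-methyl-5-(2-methyl-1,3-dioxolan-2-yl)undeca-2,8,10-trienal, via dienal 14 (not isolated)
Conditions: Dess–Martin periodinane, NaHCO3, CH2Cl2, 0 °C → rt; aqueous Na2S2O3 wash; crude aldehyde, 13 (1.05 equiv), toluene, 60 °C
Reagents that add atoms: (triphenylphosphoranylidene)acetaldehyde (13), O=CC=P(c1ccccc1)(c1ccccc1)c1ccccc1
Why: Dess–Martin oxidation followed by Wittig olefination with the formyl-stabilised ylide gives the (E)-enal under thermodynamic control; using the β-branched aldehyde crude and the ylide near stoichiometry limits self-condensation and a second homologation.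

Step 10
Reactants: 15 (2E,5R,8E)-8-methyl-5-(2-methyl-1,3-dioxolan-2-yl)undeca-2,8,10-trienal
Product: 16 (4R,5S,7R,10S)-11,11-ethylenedioxy-13-noreudesm-1-en-15-al (trans-fused; 4α-CHO, 5α-H, 10β-CH3, 7β side chain)
Conditions: (2R,5R)-5-benzyl-2-tert-butyl-3-methylimidazolidin-4-one (20 mol%), CF3CO2H (18 mol%), MeCN/H2O 98:2, 0 °C → rt
Reagents that add atoms: none
Why: The amine salt condenses with the enal to an (E)-iminium ion whose lowered LUMO lets the tethered diene add suprafacially in a concerted, asynchronous [4+2] cycloaddition, after which hydrolysis returns the catalyst; the closest known reaction type is the imidazolidinone-catalysed intramolecular Diels–Alder reaction of 2,8,10-undecatrienals to trans-fused octalins. Ring A closes by the cycloaddition itself (bonds C5–C10 and C3–C4, six-membered pericyclic transition state), and ring B closes from the four-carbon tether C6–C9 folded as a chair under the diene (fused mode, tether on the diene terminus). C10 is controlled by that chair, in which the dioxolanyl group on C7 is equatorial so that the C14 methyl ends axial and cis to it; C5 is controlled by the catalyst, whose benzyl group covers the Re face of C5 so that C10 bonds to the Si face (5S), the face the substrate chair also prefers (matched pair); C4 follows from the (E) enal geometry and the endo position of the iminium group (4R, formyl trans to C6). The step needs endo selectivity for the trans ring fusion, one diene face and survival of the ketal: the first is the normal preference of iminium-activated trienals, the second is secured jointly by the C7 substituent and the catalyst, and the third by keeping the acid below the amine loading at low temperature. The fully substituted diene terminus C10 will slow the reaction relative to unbranched trienals, which the intramolecular setting and the cationic dienophile are expected to offset.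

Step 11
Reactants: 16 (4R,5S,7R,10S)-11,11-ethylenedioxy-13-noreudesm-1-en-15-al
Product: 18 (4R,5S,7R,10S)-11,11-ethylenedioxy-13-noreudesm-1-ene, via hydrazone 17 (not isolated)
Conditions: N2H4·H2O, KOH, diethylene glycol, 120 °C, then 195 °C with removal of water, under argon
Reagents that add atoms: none
Why: Wolff–Kishner reduction (Huang–Minlon procedure) converts the formyl group into the C15 methyl by loss of N2 from the hydrazone, the ketal and the isolated alkene being stable to hot alkali.

Step 12
Reactants: 18 (4R,5S,7R,10S)-11,11-ethylenedioxy-13-noreudesm-1-ene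
Product: 19 (4S,5S,7R,10S)-11,11-ethylenedioxy-13-noreudesm-1-en-3-one
Conditions: CrO3, 3,5-dimethylpyrazole, CH2Cl2, −20 °C
Reagents that add atoms: chromium trioxide, O=[Cr](=O)=O
Why: Allylic oxidation with the CrO3–3,5-dimethylpyrazole complex should give the 1-en-3-one, because C3 is the only allylic C–H position (the other alkene terminus adjoins the quaternary C10, and C1 is the hindered neopentyl end of the allyl system); C4 settles as the equatorial 4α-methyl epimer.

Step 13
Reactants: 19 (4S,5S,7R,10S)-11,11-ethylenedioxy-13-noreudesm-1-en-3-one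
Product: 21 (7R,10S)-11,11-ethylenedioxy-13-noreudesma-1,4-dien-3-one, via silyl dienol ether 20 (not isolated)
Conditions: LDA, TMSCl, THF, −78 → 0 °C; solvent exchange; Pd(OAc)2 (1.1 equiv), MeCN, rt
Reagents that add atoms: none
Why: Saegusa–Ito oxidation: C4 is the only enolisable position of the enone, so silylation gives the 3-silyloxy-1,3-diene regiospecifically, and palladation at C4 followed by β-hydride elimination of the tertiary C5–H gives the cross-conjugated dienone.

Step 14
Reactants: 21 (7R,10S)-11,11-ethylenedioxy-13-noreudesma-1,4-dien-3-one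
Product: 22 (7R,10S)-11,11-ethylenedioxy-13-noreudesm-4-en-3-one
Conditions: H2 (1 atm), RhCl(PPh3)3 (10 mol%), benzene/EtOH 1:1, rt
Reagents that add atoms: none
Why: Homogeneous hydrogenation with RhCl(PPh3)3 reduces the cis-disubstituted C1=C2 bond but cannot coordinate the tetrasubstituted C4=C5 bond, the established selectivity for 1,4-dien-3-ones next to a quaternary C10.

Step 15
Reactants: 22 (7R,10S)-11,11-ethylenedioxy-13-noreudesm-4-en-3-one
Product: 23 (3S,7R,10S)-11,11-ethylenedioxy-13-noreudesm-4-en-3-ol (3β-OH)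
Conditions: NaBH4, CeCl3·7H2O, MeOH, −78 → −20 °C
Reagents that add atoms: none
Why: Luche reduction: cerium-assisted 1,2-reduction with hydride delivered pseudo-axially on the α face, away from the axial C10 methyl, should give the pseudo-equatorial 3β-alcohol (3S).

Step 16
Reactants: 23 (3S,7R,10S)-11,11-ethylenedioxy-13-noreudesm-4-en-3-ol
Product: 24 (3S,7R,10S)-3-(tert-butyldimethylsilyloxy)-11,11-ethylenedioxy-13-noreudesm-4-ene
Conditions: TBSCl, imidazole, DMF, rt → 40 °C
Reagents that add atoms: tert-butyldimethylsilyl chloride, CC(C)(C)[Si](C)(C)Cl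
Why: Silyl ether protection masks the hydroxyl for the strongly basic enolisation of step 18 and makes the allylic position less prone to acid-induced ionisation in step 17.

Step 17
Reactants: 24 (3S,7R,10S)-3-(tert-butyldimethylsilyloxy)-11,11-ethylenedioxy-13-noreudesm-4-ene
Product: 25 (3S,7R,10S)-3-(tert-butyldimethylsilyloxy)-13-noreudesm-4-en-11-one
Conditions: PPTS, acetone/H2O 10:1, 45 °C
Reagents that add atoms: water, O
Why: Acid-catalysed ketal hydrolysis under pyridinium tosylate is mild enough to leave the allylic silyl ether and the C7 centre α to the liberated ketone unchanged.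

Step 18
Reactants: 25 (3S,7R,10S)-3-(tert-butyldimethylsilyloxy)-13-noreudesm-4-en-11-one
Product: 26 (3S,7R,10S)-3-(tert-butyldimethylsilyloxy)-13-noreudesma-4,11-dien-11-yl trifluoromethanesulfonate
Conditions: KHMDS (1.3 equiv), THF, −78 °C (ketone added to base); PhNTf2, −78 → −20 °C
Reagents that add atoms: N-phenylbis(trifluoromethanesulfonimide), O=S(=O)(N(c1ccccc1)S(=O)(=O)C(F)(F)F)C(F)(F)F
Why: Kinetic enolate formation and O-triflation: the hindered amide base removes a methyl proton, not the C7 methine, at −78 °C, and the triflimide traps the enolate on oxygen as the terminal enol triflate without epimerising C7.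

Step 19
Reactants: 26 (3S,7R,10S)-3-(tert-butyldimethylsilyloxy)-13-noreudesma-4,11-dien-11-yl trifluoromethanesulfonate
Product: 27 methyl (3S,7R,10S)-3-(tert-butyldimethylsilyloxy)eudesma-4,11(13)-dien-12-oate
Conditions: CO (1 atm), Pd(OAc)2 (5 mol%), PPh3 (10 mol%), Et3N, MeOH/DMF, 45 °C
Reagents that add atoms: carbon monoxide, [C-]#[O+]; methanol, CO
Why: Palladium-catalysed alkoxycarbonylation of a vinyl triflate (oxidative addition to zerovalent palladium, CO insertion, methanolysis of the acyl complex) gives the 2-substituted acrylate and so adds C12 of the methyl ester.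

Step 20
Reactants: 27 methyl (3S,7R,10S)-3-(tert-butyldimethylsilyloxy)eudesma-4,11(13)-dien-12-oate
Product: 28 methyl (3S,7R,10S)-3-hydroxyeudesma-4,11(13)-dien-12-oate
Conditions: HF·pyridine, pyridine, THF, 0 °C → rt
Reagents that add atoms: none
Why: Fluoride-mediated desilylation under pyridine-buffered conditions should neither add to the acrylate nor ionise the allylic alcohol.

Step 21
Reactants: 28 methyl (3S,7R,10S)-3-hydroxyeudesma-4,11(13)-dien-12-oate; 29 angelic acid
Product: 31 methyl (3S,7R,10S)-3-[(Z)-2-methylbut-2-enoyloxy]eudesma-4,11(13)-dien-12-oate, via mixed anhydride 30 (not isolated)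
Conditions: 29, 2,4,6-trichlorobenzoyl chloride, Et3N, toluene, rt; then 28, 75 °C
Reagents that add atoms: angelic acid (29), C/C=C(C)\C(=O)O
Why: Yamaguchi esterification: the mixed anhydride of angelic acid acylates the hindered allylic alcohol on heating without a nucleophilic catalyst, conditions that preserve the (Z) geometry of angelates; C3 is not involved, so 3S is retained.

Step 22
Reactants: 31 methyl (3S,7R,10S)-3-[(Z)-2-methylbut-2-enoyloxy]eudesma-4,11(13)-dien-12-oate
Product: 32 methyl (3S,5S,7R,10S)-5-hydroperoxy-3-[(Z)-2-methylbut-2-enoyloxy]eudesma-4(15),11(13)-dien-12-oate (target)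
Conditions: O2, visible light, 5,10,15,20-tetraphenylporphyrin (1 mol%), CH2Cl2, −20 °C
Reagents that add atoms: dioxygen, O=O
Why: Schenck ene reaction of singlet oxygen with the tetrasubstituted C4=C5 bond: attack on the α face, opposite the axial C10 methyl, with hydrogen abstraction from the C15 methyl on the more crowded C15/C6 side (the α-hydrogen on C6 is pseudo-equatorial and poorly aligned) should give the 5α-hydroperoxide (5S) and the exocyclic C4=C15 bond, the acrylate and angelate alkenes being too electron-poor to react.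

**Compound list**
1 | (R)-carvone, (5R)-2-methyl-5-(prop-1-en-2-yl)cyclohex-2-en-1-one | CC(=C)[C@@H]1CC=C(C)C(=O)C1 | starting material
2 | (5R)-2-methyl-5-(3-methyl-1,2,4-trioxolan-3-yl)cyclohex-2-en-1-one (side-chain ozonide, trioxolane carbon unspecified) | CC1(OCOO1)[C@@H]2CC=C(C)C(=O)C2 | intermediate
3 | (5R)-5-acetyl-2-methylcyclohex-2-en-1-one | CC(=O)[C@@H]1CC=C(C)C(=O)C1 | intermediate
4 | (5R)-2-methyl-5-(2-methyl-1,3-dioxolan-2-yl)cyclohex-2-en-1-one | CC1(OCCO1)[C@@H]2CC=C(C)C(=O)C2 | intermediate
5 | (5R)-2-hydroperoxy-2-methyl-5-(2-methyl-1,3-dioxolan-2-yl)cyclohexan-1-one (C2 epimers) | CC1(OCCO1)[C@@H]2CCC(C)(OO)C(=O)C2 | intermediate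
6 | (5R)-2-hydroxy-2-methyl-5-(2-methyl-1,3-dioxolan-2-yl)cyclohexan-1-one (C2 epimers) | CC1(OCCO1)[C@@H]2CCC(C)(O)C(=O)C2 | intermediate
7 | methyl (3R)-3-(2-methyl-1,3-dioxolan-2-yl)-6-oxoheptanoate | COC(=O)C[C@@H](CCC(C)=O)C1(C)OCCO1 | intermediate
8 | triethyl phosphonoacetate | CCOC(=O)CP(=O)(OCC)OCC | starting material
9 | 1-ethyl 8-methyl (2E,6R)-3-methyl-6-(2-methyl-1,3-dioxolan-2-yl)oct-2-enedioate | CCOC(=O)/C=C(\C)CC[C@H](CC(=O)OC)C1(C)OCCO1 | intermediate
10 | (2E,6R)-3-methyl-6-(2-methyl-1,3-dioxolan-2-yl)oct-2-ene-1,8-diol | OC/C=C(\C)CC[C@H](CCO)C1(C)OCCO1 | intermediate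
11 | (2E,6R)-8-hydroxy-3-methyl-6-(2-methyl-1,3-dioxolan-2-yl)oct-2-enal | O=C/C=C(\C)CC[C@H](CCO)C1(C)OCCO1 | intermediate
12 | (3R,6E)-6-methyl-3-(2-methyl-1,3-dioxolan-2-yl)nona-6,8-dien-1-ol | OCC[C@@H](CC/C(C)=C/C=C)C1(C)OCCO1 | intermediate
13 | (triphenylphosphoranylidene)acetaldehyde | O=CC=P(c1ccccc1)(c1ccccc1)c1ccccc1 | starting material
14 | (3R,6E)-6-methyl-3-(2-methyl-1,3-dioxolan-2-yl)nona-6,8-dienal | O=CC[C@@H](CC/C(C)=C/C=C)C1(C)OCCO1 | intermediate
15 | (2E,5R,8E)-8-methyl-5-(2-methyl-1,3-dioxolan-2-yl)undeca-2,8,10-trienal | O=C/C=C/C[C@H](C1(C)OCCO1)CC/C(C)=C/C=C | intermediate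
16 | (4R,5S,7R,10S)-11,11-ethylenedioxy-13-noreudesm-1-en-15-al | CC1(OCCO1)[C@@H]2CC[C@@]3(C)C=CC[C@@H](C=O)[C@@H]3C2 | intermediate
17 | hydrazone of 16 | CC1(OCCO1)[C@@H]2CC[C@@]3(C)C=CC[C@@H](C=NN)[C@@H]3C2 | intermediate
18 | (4R,5S,7R,10S)-11,11-ethylenedioxy-13-noreudesm-1-ene | CC1(OCCO1)[C@@H]2CC[C@@]3(C)C=CC[C@@H](C)[C@@H]3C2 | intermediate
19 | (4S,5S,7R,10S)-11,11-ethylenedioxy-13-noreudesm-1-en-3-one | CC1(OCCO1)[C@@H]2CC[C@@]3(C)C=CC(=O)[C@@H](C)[C@@H]3C2 | intermediate
20 | (7R,10S)-11,11-ethylenedioxy-3-(trimethylsilyloxy)-13-nor-5αH-eudesma-1,3-diene | CC1(OCCO1)[C@@H]2CC[C@@]3(C)C=CC(O[Si](C)(C)C)=C(C)[C@@H]3C2 | intermediate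
21 | (7R,10S)-11,11-ethylenedioxy-13-noreudesma-1,4-dien-3-one | CC1(OCCO1)[C@@H]2CC[C@@]3(C)C=CC(=O)C(C)=C3C2 | intermediate
22 | (7R,10S)-11,11-ethylenedioxy-13-noreudesm-4-en-3-one | CC1(OCCO1)[C@@H]2CC[C@@]3(C)CCC(=O)C(C)=C3C2 | intermediate
23 | (3S,7R,10S)-11,11-ethylenedioxy-13-noreudesm-4-en-3-ol | CC1(OCCO1)[C@@H]2CC[C@@]3(C)CC[C@H](O)C(C)=C3C2 | intermediate
24 | (3S,7R,10S)-3-(tert-butyldimethylsilyloxy)-11,11-ethylenedioxy-13-noreudesm-4-ene | CC1(OCCO1)[C@@H]2CC[C@@]3(C)CC[C@H](O[Si](C)(C)C(C)(C)C)C(C)=C3C2 | intermediate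
25 | (3S,7R,10S)-3-(tert-butyldimethylsilyloxy)-13-noreudesm-4-en-11-one | CC(=O)[C@@H]1CC[C@@]2(C)CC[C@H](O[Si](C)(C)C(C)(C)C)C(C)=C2C1 | intermediate
26 | (3S,7R,10S)-3-(tert-butyldimethylsilyloxy)-13-noreudesma-4,11-dien-11-yl trifluoromethanesulfonate | C=C(OS(=O)(=O)C(F)(F)F)[C@@H]1CC[C@@]2(C)CC[C@H](O[Si](C)(C)C(C)(C)C)C(C)=C2C1 | intermediate
27 | methyl (3S,7R,10S)-3-(tert-butyldimethylsilyloxy)eudesma-4,11(13)-dien-12-oate | C=C(C(=O)OC)[C@@H]1CC[C@@]2(C)CC[C@H](O[Si](C)(C)C(C)(C)C)C(C)=C2C1 | intermediate
28 | methyl (3S,7R,10S)-3-hydroxyeudesma-4,11(13)-dien-12-oate | C=C(C(=O)OC)[C@@H]1CC[C@@]2(C)CC[C@H](O)C(C)=C2C1 | intermediate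
29 | angelic acid, (Z)-2-methylbut-2-enoic acid | C/C=C(C)\C(=O)O | starting material
30 | (Z)-2-methylbut-2-enoic 2,4,6-trichlorobenzoic anhydride | C/C=C(C)\C(=O)OC(=O)c1c(Cl)cc(Cl)cc1Cl | intermediate
31 | methyl (3S,7R,10S)-3-[(Z)-2-methylbut-2-enoyloxy]eudesma-4,11(13)-dien-12-oate | C=C(C(=O)OC)[C@@H]1CC[C@@]2(C)CC[C@H](OC(=O)/C(C)=C\C)C(C)=C2C1 | intermediate
32 | methyl (3S,5S,7R,10S)-5-hydroperoxy-3-[(Z)-2-methylbut-2-enoyloxy]eudesma-4(15),11(13)-dien-12-oate | C=C(C(=O)OC)[C@@H]1CC[C@@]2(C)CC[C@H](OC(=O)/C(C)=C\C)C(=C)[C@]2(OO)C1 | target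

**Step count**
Total: 22 steps. Longest linear sequence: 22 steps, from (R)-carvone.

**Steps most likely to fail**

Step 10. The C14 methyl sits on the inside of the diene, so the s-cis geometry and the approach to the iminium carbon are hindered. A slow cycloaddition would leave time for iminium-initiated oligomerisation of the diene, hydrolysis of the ketal, or leakage through the exo mode. The fallback changes the activation from an iminium ion to a chelated imide and sets out from dienol 12. Dess–Martin oxidation gives dienal 14, this time isolated. Horner–Wadsworth–Emmons olefination with diethyl [2-oxo-2-(2-oxo-1,3-oxazolidin-3-yl)ethyl]phosphonate (LiCl, i-Pr2NEt, MeCN) gives the (E)-trienimide F1. Me2AlCl (CH2Cl2, −30 °C) chelates the imide and promotes the endo cycloaddition to the trans-fused imide F2, the diene face again being set by the equatorial C7 substituent. LiBH4 (THF, MeOH) releases the primary alcohol F3, and Dess–Martin oxidation returns the route to aldehyde 16.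

Step 22. Hydrogen may be abstracted from C6 or from the acyloxy-bearing C3 rather than from the C15 methyl, oxygen may attack the β face, and the allylic hydroperoxide may rearrange by a radical path in the presence of the two unsaturated esters. The fallback moves the oxygenation ahead of the esterification and sets out from silyl ether 27. Photooxygenation under the same sensitised conditions gives the hydroperoxide F4, the bulky 3β-silyloxy group screening the β face. The hydroperoxide is masked with 2-methoxypropene and PPTS as the peroxyketal F5. Bu4NF in THF removes the silyl group to give the alcohol F6. Yamaguchi esterification with angelic acid 29 gives the angelate F7. Aqueous acetic acid in THF cleaves the peroxyketal and returns the route to the target 32.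

Step 13. Deprotonation at C4 may be slow because that hydrogen is syn-axial to the C10 methyl, palladation of the tetrasubstituted enol ether may be incomplete, and β-hydride elimination may run toward the C15 methyl to give the exocyclic enone. The fallback replaces the palladium step by halogenation–dehydrohalogenation and sets out from silyl dienol ether 20. N-Bromosuccinimide (THF, 0 °C) brominates C4 to give the bromo enone F8 (either C4 epimer). Li2CO3 and LiBr in DMF at 120 °C eliminate HBr toward C5 into conjugation and return the route to dienone 21.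

**Further compounds**
F1 | step 10 | 3-[(2E,5R,8E)-8-methyl-5-(2-methyl-1,3-dioxolan-2-yl)undeca-2,8,10-trienoyl]-1,3-oxazolidin-2-one | O=C(/C=C/C[C@H](C1(C)OCCO1)CC/C(C)=C/C=C)N1CCOC1=O
F2 | step 10 | 3-[(4R,5S,7R,10S)-11,11-ethylenedioxy-13-noreudesm-1-en-15-oyl]-1,3-oxazolidin-2-one | CC1(OCCO1)[C@@H]2CC[C@@]3(C)C=CC[C@@H](C(=O)N4CCOC4=O)[C@@H]3C2
F3 | step 10 | (4R,5S,7R,10S)-11,11-ethylenedioxy-13-noreudesm-1-en-15-ol | CC1(OCCO1)[C@@H]2CC[C@@]3(C)C=CC[C@@H](CO)[C@@H]3C2
F4 | step 22 | methyl (3S,5S,7R,10S)-3-(tert-butyldimethylsilyloxy)-5-hydroperoxyeudesma-4(15),11(13)-dien-12-oate | C=C(C(=O)OC)[C@@H]1CC[C@@]2(C)CC[C@H](O[Si](C)(C)C(C)(C)C)C(=C)[C@]2(OO)C1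
F5 | step 22 | methyl (3S,5S,7R,10S)-3-(tert-butyldimethylsilyloxy)-5-[(2-methoxypropan-2-yl)peroxy]eudesma-4(15),11(13)-dien-12-oate | C=C(C(=O)OC)[C@@H]1CC[C@@]2(C)CC[C@H](O[Si](C)(C)C(C)(C)C)C(=C)[C@]2(OOC(C)(C)OC)C1
F6 | step 22 | methyl (3S,5S,7R,10S)-3-hydroxy-5-[(2-methoxypropan-2-yl)peroxy]eudesma-4(15),11(13)-dien-12-oate | C=C(C(=O)OC)[C@@H]1CC[C@@]2(C)CC[C@H](O)C(=C)[C@]2(OOC(C)(C)OC)C1
F7 | step 22 | methyl (3S,5S,7R,10S)-5-[(2-methoxypropan-2-yl)peroxy]-3-[(Z)-2-methylbut-2-enoyloxy]eudesma-4(15),11(13)-dien-12-oate | C=C(C(=O)OC)[C@@H]1CC[C@@]2(C)CC[C@H](OC(=O)/C(C)=C\C)C(=C)[C@]2(OOC(C)(C)OC)C1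
F8 | step 13 | (5R,7R,10S)-4-bromo-11,11-ethylenedioxy-13-noreudesm-1-en-3-one (C4 epimers) | CC1(OCCO1)[C@@H]2CC[C@@]3(C)C=CC(=O)C(C)(Br)[C@@H]3C2
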